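**Retrosynthetic overview**
1. Presumed biosynthesis: prenylated cyclodeca-1,6-diene → transannular [2+2] → spatane (5-4-5) → oxidative scission of the cyclobutane bond C6–C7 (C6 ketone, C7–O). The route copies both events.
2. Target ⇐ E1cB loss of a C4 acetate and alkoxy-radical scission of a C6 cyclobutanol with O2 capture at C7 ⇐ spatane-type cyclobutanol (Z side chain by Wittig on a C10 acetyl).
3. Spatane core ⇐ transannular [2+2] of a ten-membered 1,6-diene (C1=C2, C6=C7) whose enol C6=C7 sits in a δ-lactone (C4–O–C18(=O)–C7) that dictates every new stereocentre.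
4. Macrocycle ⇐ RCM (C1=C2) ⇐ pyranone enol pivalate ⇐ reductive alkylation (C7–C8) of pyranone 6 (crotylboration, Claisen condensation) with aldehyde 13 (CBS reduction, Claisen rearrangement).
5. Ring order: temporary δ-lactone → ten-membered carbocycle → rings A and B plus cyclobutane in one photochemical step → cyclobutane and lactone opened.

Assumption: the side-chain olefin is Z as written in the SMILES (C10 and C13 cis). Locants C1–C20 are biogenetic: ring A = C2–C6 (CH3 on C3), ring B = C1 and C7–C10 (C18 on C7), side chain C11–C15 on C10.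

**Step 1**
Reactants: 1 methyl 3,3-dimethoxypropanoate
Product: 3 methyl (3R,4S)-3-hydroxy-4-methylhex-5-enoate, via methyl 3-oxopropanoate 2 (not isolated)
Conditions: TFA/H2O, CH2Cl2, 0 °C; crude aldehyde, then (E)-crotyl-B(Ipc)2 [from (−)-Ipc2BOMe, trans-but-2-ene, KOt-Bu, n-BuLi, BF3·OEt2], THF/Et2O, −78 °C; NaOH, H2O2
Reagents that add atoms: water O; (E)-but-2-enylbis(isopinocampheyl)borane C/C=C/CB([C@@H]1C[C@@H]2C[C@H]([C@H]1C)C2(C)C)[C@@H]1C[C@@H]2C[C@H]([C@H]1C)C2(C)C
Why: Acid hydrolysis frees the aldehyde and Brown crotylboration (base-free, −78 °C) through a closed chair transition state gives the anti adduct, the (+)-α-pinene-derived reagent setting C4 (3R) and C3 (4S) together.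

**Step 2**
Reactants: 3 methyl (3R,4S)-3-hydroxy-4-methylhex-5-enoate; 4 tert-butyl acetate
Product: 6 (6R)-6-[(2S)-but-3-en-2-yl]-4-hydroxy-5,6-dihydro-2H-pyran-2-one, via keto ester 5 (not isolated)
Conditions: LiN(i-Pr)2, 4 (4 equiv), THF, −78 → −20 °C; aq. NH4Cl; then TFA, CH2Cl2, rt
Reagents that add atoms: none
Why: Crossed Claisen condensation of the methyl ester with excess lithium tert-butyl acetate gives the δ-hydroxy β-keto ester, and TFA cleaves the tert-butyl group and lactonizes it to the enolized β-keto δ-lactone without touching C3 or C4.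

**Step 3**
Reactants: 7 methacrolein; 8 1-(triphenyl-λ5-phosphanylidene)propan-2-one
Product: 9 (3E)-5-methylhexa-3,5-dien-2-one
Conditions: CH2Cl2, 40 °C
Reagents that add atoms: none
Why: Wittig olefination with a stabilized ylide gives the E-enone selectively.

**Step 4**
Reactants: 9 (3E)-5-methylhexa-3,5-dien-2-one
Product: 10 (2R,3E)-5-methylhexa-3,5-dien-2-ol
Conditions: (S)-2-methyl-CBS-oxazaborolidine (10 mol%), catecholborane, toluene, −78 °C
Reagents that add atoms: none
Why: Corey–Bakshi–Shibata reduction gives clean 1,2-reduction, the alkenyl group acting as the large substituent so that the (S)-catalyst delivers the (R)-carbinol.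

**Step 5**
Reactants: 10 (2R,3E)-5-methylhexa-3,5-dien-2-ol; 11 vinyl acetate
Product: 13 (3R,4E)-3-(prop-1-en-2-yl)hex-4-enal, via allyl vinyl ether 12 (not isolated)
Conditions: [Ir(cod)Cl]2 (1 mol%), Na2CO3, toluene, 100 °C; then 140 °C (sealed tube)
Reagents that add atoms: none
Why: Iridium-catalysed vinyl transfer gives the allyl vinyl ether, and its Claisen rearrangement through a chair with the methyl equatorial transfers the carbinol chirality to C10 (R) and forms the E-propenyl group.

**Step 6**
Reactants: 6 (6R)-6-[(2S)-but-3-en-2-yl]-4-hydroxy-5,6-dihydro-2H-pyran-2-one; 13 (3R,4E)-3-(prop-1-en-2-yl)hex-4-enal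
Product: 15 (6R)-6-[(2S)-but-3-en-2-yl]-4-hydroxy-3-[(3R,4E)-3-(prop-1-en-2-yl)hex-4-en-1-yl]-5,6-dihydro-2H-pyran-2-one, via Knoevenagel alkylidene 14 (not isolated)
Conditions: L-proline (20 mol%), diethyl 2,6-dimethyl-1,4-dihydropyridine-3,5-dicarboxylate, CH2Cl2, rt
Reagents that add atoms: none
Why: Organocatalytic three-component reductive alkylation (Knoevenagel condensation at C7 of the cyclic 1,3-dicarbonyl, then Hantzsch-ester conjugate reduction) forms C7–C8 under neutral conditions that leave all stereocentres and isolated alkenes untouched.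

**Step 7**
Reactants: 15 the 3-alkyl-4-hydroxypyranone
Product: 16 (6R)-6-[(2S)-but-3-en-2-yl]-2-oxo-3-[(3R,4E)-3-(prop-1-en-2-yl)hex-4-en-1-yl]-5,6-dihydro-2H-pyran-4-yl 2,2-dimethylpropanoate
Conditions: PivCl, Et3N, CH2Cl2, 0 °C
Reagents that add atoms: pivaloyl chloride CC(C)(C)C(Cl)=O
Why: O-acylation of the vinylogous acid fixes the C6=C7 enol as the photoactive β-acyloxy enoate and masks its acidity for the metathesis.

**Step 8**
Reactants: 16 the enol pivalate
Product: 17 lactone-bridged (1Z)-cyclodeca-1,6-diene pivalate (3S,4R,10R)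
Conditions: second-generation Grubbs catalyst (10 mol%), toluene (0.5 mM), 80 °C
Reagents that add atoms: none
Why: Ring-closing metathesis joins the terminal vinyl and the propenyl group (propene lost), both more reactive than the 1,1-disubstituted isopropenyl and the tetrasubstituted enol ester, and the C1=C2 geometry is immaterial because it is consumed in step 9.

**Step 9**
Reactants: 17 the bridged macrocycle
Product: 18 lactone-bridged cis-anti-cis tricyclic photoadduct (C6 pivalate; C10 isopropenyl)
Conditions: hν (300 nm), acetone, 2 mM, degassed, 10 °C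
Reagents that add atoms: none
Why: Proposed new method: triplet-sensitized transannular [2+2] photocycloaddition of the 4-acyloxy-dihydropyranone C6=C7 with the C1=C2 alkene held above it by the ansa bridge, the closest known reaction type being the intramolecular enone–alkene [2+2] of tetronates and dioxinones, in which five-membered closures C7–C1 and C6–C2 form rings B and A with the cyclobutane at once and the δ-lactone leaves one way to fold: C18 and C5 are cis on C6=C7 so ring B closes on the face opposite ring A, ring A closes cis to the C4–C3 bond so that (4R) fixes C6 and C2 and then C7 and C1, which places the (3S)-methyl and the (10R)-isopropenyl cis to the C1–C2 bond, while attack on the isopropenyl group would have to occur at its fully substituted carbon.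

**Step 10**
Reactants: 18 the photoadduct
Product: 20 C10 methyl ketone of the photoadduct, via secondary ozonide 19 (not isolated)
Conditions: O3, CH2Cl2, −78 °C; then PPh3
Reagents that add atoms: ozone [O-][O+]=O
Why: Ozonolysis cleaves the only remaining C=C, and the neutral reductive work-up keeps the acetyl group in its cis (endo) position at C10.

**Step 11**
Reactants: 21 5-bromo-2-methylpent-2-ene; 22 triphenylphosphane
Product: 23 (4-methylpent-3-en-1-yl)triphenylphosphonium bromide
Conditions: MeCN, reflux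
Reagents that add atoms: none
Why: SN2 quaternization of the primary bromide gives the phosphonium salt.

**Step 12**
Reactants: 20 the methyl ketone; 23 the phosphonium bromide
Product: 24 (11Z)-side-chain photoadduct lactone
Conditions: KN(SiMe3)2, THF, 0 °C; then 20, −78 → 0 °C
Reagents that add atoms: none
Why: Salt-free Wittig olefination of an α-branched methyl ketone with a non-stabilized ylide places the ylide substituent cis to the larger ketone substituent (Z major), the ketone reacts ahead of the lactone and the hindered pivalate, and the minor E isomer is removed on AgNO3-impregnated silica.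

**Step 13**
Reactants: 24 the Wittig product
Product: 25 cyclobutanol triol (C4–OH, C6–OH, C18–OH)
Conditions: LiAlH4, THF, −20 °C → rt
Reagents that add atoms: none
Why: Hydride reduction opens the unhindered δ-lactone first (C18H2OH and C4–OH) and then cleaves the tertiary pivalate, so the C6 alkoxide appears only when no β-carbonyl is left for a retro-aldol.

**Step 14**
Reactants: 25 the triol
Product: 26 C4,C18-diacetate cyclobutanol
Conditions: Ac2O, pyridine, 0 °C → rt
Reagents that add atoms: acetic anhydride CC(=O)OC(C)=O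
Why: Acylation takes the primary and secondary hydroxyls and leaves the tertiary cyclobutanol free.

**Step 15**
Reactants: 26 the diacetate
Product: 29 target CNP0222995.1, via hydroperoxide 27 (not isolated), via acetoxy hydroxy ketone 28 (not isolated)
Conditions: Mn(acac)3 (10 mol%), O2 (1 atm), EtOH, rt; PPh3; then DBU, CH2Cl2, 0 °C, 15 min
Reagents that add atoms: dioxygen O=O
Why: Manganese-catalysed aerobic ring opening of the cyclobutanol (alkoxy-radical β-scission toward the tertiary C7 radical) gives the C6 ketone, O2 adds to C7 anti to the ring A substituent on C1 (7R), PPh3 reduces the hydroperoxide, and brief E1cB elimination of the C4 acetate gives the enone without epimerizing C2 or C3.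

**Compound list**
1 | methyl 3,3-dimethoxypropanoate | COC(=O)CC(OC)OC | starting material
2 | methyl 3-oxopropanoate | COC(=O)CC=O | intermediate
3 | methyl (3R,4S)-3-hydroxy-4-methylhex-5-enoate | COC(=O)C[C@@H](O)[C@@H](C)C=C | intermediate
4 | tert-butyl acetate | CC(=O)OC(C)(C)C | starting material
5 | tert-butyl (5R,6S)-5-hydroxy-6-methyl-3-oxooct-7-enoate | CC(C)(C)OC(=O)CC(=O)C[C@@H](O)[C@@H](C)C=C | intermediate
6 | (6R)-6-[(2S)-but-3-en-2-yl]-4-hydroxy-5,6-dihydro-2H-pyran-2-one | OC1=CC(=O)O[C@H](C1)[C@@H](C)C=C | intermediate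
7 | methacrolein | CC(=C)C=O | starting material
8 | 1-(triphenyl-λ5-phosphanylidene)propan-2-one | CC(=O)C=P(c1ccccc1)(c1ccccc1)c1ccccc1 | starting material
9 | (3E)-5-methylhexa-3,5-dien-2-one | CC(=O)/C=C/C(C)=C | intermediate
10 | (2R,3E)-5-methylhexa-3,5-dien-2-ol | C[C@@H](O)/C=C/C(C)=C | intermediate
11 | vinyl acetate | CC(=O)OC=C | starting material
12 | (2R,3E)-2-(ethenyloxy)-5-methylhexa-3,5-diene | C[C@@H](OC=C)/C=C/C(C)=C | intermediate
13 | (3R,4E)-3-(prop-1-en-2-yl)hex-4-enal | O=CC[C@H](/C=C/C)C(C)=C | intermediate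
14 | (6R)-6-[(2S)-but-3-en-2-yl]-3-[(3R,4E)-3-(prop-1-en-2-yl)hex-4-en-1-ylidene]oxane-2,4-dione (E/Z mixture at the new C=C) | C=C[C@H](C)[C@H]1CC(=O)C(=CC[C@H](/C=C/C)C(C)=C)C(=O)O1 | intermediate
15 | (6R)-6-[(2S)-but-3-en-2-yl]-4-hydroxy-3-[(3R,4E)-3-(prop-1-en-2-yl)hex-4-en-1-yl]-5,6-dihydro-2H-pyran-2-one | C=C[C@H](C)[C@H]1CC(O)=C(CC[C@H](/C=C/C)C(C)=C)C(=O)O1 | intermediate
16 | 4-pivalate of 15 | C=C[C@H](C)[C@H]1CC(OC(=O)C(C)(C)C)=C(CC[C@H](/C=C/C)C(C)=C)C(=O)O1 | intermediate
17 | ten-membered carbocycle C1–C10 (C1=C2 Z; C6=C7 enol pivalate) bridged by the δ-lactone C4–O–C18(=O)–C7; (3S)-methyl, (4R), (10R)-isopropenyl | CC(=C)[C@@H]1CCC2=C(OC(=O)C(C)(C)C)C[C@@H](OC2=O)[C@@H](C)/C=C\1 | intermediate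
18 | spatane-type tricycle: cyclobutane C1–C2–C6–C7 cis-fused to ring A and ring B on opposite faces (H1/H2 trans); lactone C7–C18(=O)–O–C4 on the ring A face; C6–OPiv; C3–CH3 and C10–isopropenyl cis to the C1–C2 bond | CC(=C)[C@@H]1CC[C@]23C(=O)O[C@@H]4C[C@@]2(OC(=O)C(C)(C)C)[C@H]([C@H]13)[C@@H]4C | intermediate
19 | 1,2,4-trioxolane (secondary ozonide) of 18 at the isopropenyl group | CC1(OCOO1)[C@@H]2CC[C@]34C(=O)O[C@@H]5C[C@@]3(OC(=O)C(C)(C)C)[C@H]([C@H]24)[C@@H]5C | intermediate
20 | 18 with C10 acetyl in place of isopropenyl | CC(=O)[C@@H]1CC[C@]23C(=O)O[C@@H]4C[C@@]2(OC(=O)C(C)(C)C)[C@H]([C@H]13)[C@@H]4C | intermediate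
21 | 5-bromo-2-methylpent-2-ene | CC(C)=CCCBr | starting material
22 | triphenylphosphane | c1ccc(cc1)P(c1ccccc1)c1ccccc1 | starting material
23 | (4-methylpent-3-en-1-yl)triphenylphosphonium bromide | CC(C)=CCC[P+](c1ccccc1)(c1ccccc1)c1ccccc1.[Br-] | intermediate
24 | 18 with the (Z)-6-methylhepta-2,5-dien-2-yl side chain on C10 | CC(C)=CC/C=C(/C)[C@@H]1CC[C@]23C(=O)O[C@@H]4C[C@@]2(OC(=O)C(C)(C)C)[C@H]([C@H]13)[C@@H]4C | intermediate
25 | tricyclic triol: C6 cyclobutanol, C7–CH2OH, C4–OH (C4–OH cis to C3–CH3) | CC(C)=CC/C=C(/C)[C@@H]1CC[C@]2(CO)[C@@]3(O)C[C@@H](O)[C@@H](C)[C@H]3[C@H]12 | intermediate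
26 | 25 as C18 and C4 diacetate | CC(C)=CC/C=C(/C)[C@@H]1CC[C@]2(COC(C)=O)[C@@]3(O)C[C@@H](OC(C)=O)[C@@H](C)[C@H]3[C@H]12 | intermediate
27 | ring-opened C6 ketone with C7 hydroperoxide and C4 acetate | CC(=O)OC[C@@]1(OO)CC[C@@H](/C(C)=C\CC=C(C)C)[C@H]1[C@H]1C(=O)C[C@@H](OC(C)=O)[C@H]1C | intermediate
28 | as 27 with C7–OH | CC(=O)OC[C@@]1(O)CC[C@@H](/C(C)=C\CC=C(C)C)[C@H]1[C@H]1C(=O)C[C@@H](OC(C)=O)[C@H]1C | intermediate
29 | CNP0222995.1, (1S,2S,3R,7R,10R; 11Z) | CC(=O)OC[C@@]1(O)CC[C@@H](/C(C)=C\CC=C(C)C)[C@H]1[C@H]1C(=O)C=C[C@H]1C | target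

**Step count and risks**
Total steps: 15. Longest linear sequence: 12 (steps 3–10 and 12–15, from methacrolein 7).

Most likely to fail, first: step 8. The ring closure gives a strained bridged ten-membered ring between two branched alkenes. The fallback closes the carbocycle before the lactone. It sets out from keto ester 5 (isolated after the Claisen condensation) and aldehyde 13. Proline/Hantzsch-ester reductive alkylation of the open-chain β-keto ester gives the alkylated keto ester F1. Ring-closing metathesis on this unbridged, flexible diene gives the ten-membered β-keto ester F2. TFA then cleaves the tert-butyl ester and closes the δ-lactone across the ring to the bridged hydroxypyranone F3. PivCl/Et3N returns to 17.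

Second: step 9. The photocycloaddition is unprecedented in this setting; the isopropenyl group may compete for the excited enoate, and the enol ester may undergo an acyl shift. The fallback removes the second alkene before irradiation. It sets out from 17. OsO4 (cat.)/N-methylmorpholine N-oxide dihydroxylates the unhindered isopropenyl group to the diol F4. 2,2-Dimethoxypropane/PPTS gives the acetonide F5. Irradiation as in step 9 then involves a single alkene and gives the photoadduct acetonide F6. H5IO6 in wet EtOAc unmasks and cleaves the glycol, returning at 20 without ozonolysis.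

Third: step 12. The ketone is hindered and the Z/E ratio of a Wittig reaction on a methyl ketone is uncertain. The fallback is a stepwise Horner–Wittig sequence. It sets out from 20 and 23. Aqueous NaOH converts 23 into the phosphane oxide F7. Its lithio derivative (n-BuLi, THF, −78 °C) adds to ketone 20, and the diastereomeric adducts are separated. The β-hydroxy phosphane oxide F8 with the matching C11/C12 relationship undergoes stereospecific syn-elimination with NaH in DMF to give the Z olefin, returning at 24.

**Further compounds**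
F1 | step 8 | tert-butyl (5R,6S)-5-hydroxy-6-methyl-3-oxo-2-[(3R,4E)-3-(prop-1-en-2-yl)hex-4-en-1-yl]oct-7-enoate (C2 epimers) | C=C[C@H](C)[C@H](O)CC(=O)C(CC[C@H](/C=C/C)C(C)=C)C(=O)OC(C)(C)C
F2 | step 8 | unbridged ten-membered β-keto tert-butyl ester (C1=C2 Z; C4–OH; C10 isopropenyl) | CC(=C)[C@@H]1CCC(C(=O)OC(C)(C)C)C(=O)C[C@@H](O)[C@@H](C)/C=C\1
F3 | step 8 | lactone-bridged 4-hydroxypyranone (17 without the pivaloyl group) | CC(=C)[C@@H]1CCC2=C(O)C[C@@H](OC2=O)[C@@H](C)/C=C\1
F4 | step 9 | 17 with the isopropenyl group as its 1,2-diol (C11 epimers) | CC(O)(CO)[C@@H]1CCC2=C(OC(=O)C(C)(C)C)C[C@@H](OC2=O)[C@@H](C)/C=C\1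
F5 | step 9 | acetonide of F4 | CC1(COC(C)(C)O1)[C@@H]2CCC3=C(OC(=O)C(C)(C)C)C[C@@H](OC3=O)[C@@H](C)/C=C\2
F6 | step 9 | photoadduct of F5 (18 with the glycol acetonide in place of isopropenyl) | CC1(COC(C)(C)O1)[C@@H]2CC[C@]34C(=O)O[C@@H]5C[C@@]3(OC(=O)C(C)(C)C)[C@H]([C@H]24)[C@@H]5C
F7 | step 12 | (4-methylpent-3-en-1-yl)diphenylphosphane oxide | CC(C)=CCCP(=O)(c1ccccc1)c1ccccc1
F8 | step 12 | β-hydroxy phosphane oxide adduct of 20 (C11/C12 diastereomer that gives Z on syn-elimination) | CC(C)=CC[C@@H](P(=O)(c1ccccc1)c1ccccc1)[C@@](C)(O)[C@@H]1CC[C@]23C(=O)O[C@@H]4C[C@@]2(OC(=O)C(C)(C)C)[C@H]([C@H]13)[C@@H]4C
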